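**Retrosynthetic overview**
- The target comes from its bis-MOM ether, which comes from the fully assembled acetophenone by Claisen–Schmidt condensation with benzaldehyde. Rings A–D are all bought; no ring is formed.
- The E-C5=C6 alkene is cut by cross-metathesis into a 3,3-diarylpropene (rings A and B, C-7 stereocentre) and an (R)-homoallylic alcohol (ring C, C-3 set by Keck allylation).
- The C-7–ring A bond and the (S) centre come from a proposed catalytic enantioselective aromatic Claisen rearrangement of an ortho-acetylaryl cinnamyl ether. The [3,3] topology and the blocked second ortho position fix the site on ring A.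
- The ether comes from a Mitsunobu reaction of 4'-O-MOM-protected 2',4'-dihydroxy-6'-methoxyacetophenone with p-coumaryl alcohol pivalate.

**Assumptions**
- The SMILES is read as 7S (diarylmethine carbon) and 3R (carbinol carbon). Heptanoid carbons C-1 to C-7 run from the CH2 on ring C to the diarylmethine carbon. Ring A carbons are primed, with C-1' bearing the acyl group.
- p-Coumaryl alcohol and both antipodes of t-Bu-box, 2,2'-(propane-2,2-diyl)bis(4-tert-butyl-4,5-dihydro-1,3-oxazole), are taken as commercial.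

**Route**

Step 1
Reactants: 1 1-(2,4-dihydroxy-6-methoxyphenyl)ethan-1-one
Product: 2 1-[2-hydroxy-6-methoxy-4-(methoxymethoxy)phenyl]ethan-1-one
Conditions: MOMCl (1.1 equiv), i-Pr2NEt (1.5 equiv), CH2Cl2, 0 °C → rt
Reagents that add atoms: chloromethyl methyl ether, COCCl
Why: Only the 4'-hydroxyl is free of the hydrogen bond to the ketone, so base-mediated O-alkylation with the α-chloro ether (Williamson-type MOM protection) takes place there alone and leaves the chelated 2'-hydroxyl for step 3.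

Step 2
Reactants: 3 4-[(1E)-3-hydroxyprop-1-en-1-yl]phenol (p-coumaryl alcohol)
Product: 4 4-[(1E)-3-hydroxyprop-1-en-1-yl]phenyl 2,2-dimethylpropanoate
Conditions: PivCl (1.05 equiv), 1 M aq NaOH (1.1 equiv), THF, 0 °C
Reagents that add atoms: pivaloyl chloride, CC(C)(C)C(Cl)=O
Why: Schotten–Baumann acylation, in which one equivalent of hydroxide ionises only the phenol and the phenoxide is acylated much faster than the neutral allylic alcohol; the pivalate also makes ring B less electron-rich for step 4.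

Step 3
Reactants: 2 1-[2-hydroxy-6-methoxy-4-(methoxymethoxy)phenyl]ethan-1-one; 4 4-[(1E)-3-hydroxyprop-1-en-1-yl]phenyl 2,2-dimethylpropanoate
Product: 5 4-[(1E)-3-[2-acetyl-3-methoxy-5-(methoxymethoxy)phenoxy]prop-1-en-1-yl]phenyl 2,2-dimethylpropanoate
Conditions: PPh3, DIAD, THF, 0 °C → rt
Reagents that add atoms: none
Why: Mitsunobu etherification, in which the acidic ketone-chelated phenol attacks the oxyphosphonium salt of the primary allylic alcohol by SN2 at CH2, so the linear E-cinnamyl ether forms on O-2' only (O-4' is blocked).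

Step 4
Reactants: 5 4-[(1E)-3-[2-acetyl-3-methoxy-5-(methoxymethoxy)phenoxy]prop-1-en-1-yl]phenyl 2,2-dimethylpropanoate
Product: 7 4-[(1S)-1-[3-acetyl-2-hydroxy-4-methoxy-6-(methoxymethoxy)phenyl]prop-2-en-1-yl]phenyl 2,2-dimethylpropanoate, via ortho-dienone 6 (not isolated)
Conditions: [Cu((R,R)-t-Bu-box)](SbF6)2 (10 mol %), 4 Å MS, CH2Cl2, −20 °C → rt
Reagents that add atoms: none
Why: Proposed new method: a cationic divalent copper bis(oxazoline) Lewis acid binds 5 through the ketone oxygen and the aryl ether oxygen in a six-membered chelate, which polarises the O–CH2 bond and lowers the barrier of the concerted [3,3] shift to the only free ortho carbon (C-3', electron-rich through the para methoxy and ortho methoxymethoxy groups), the 4-pivaloyloxy group on ring B being chosen to keep the allyl fragment from ionising to a free cinnamyl cation; the tert-butyl group beside the bound ether oxygen forces the cinnamyl unit over one face of the arene, and the chair transition state with the aryl group pseudo-equatorial then presents the Si face of the aryl-bearing alkene carbon to C-3', giving (S) after tautomerisation of dienone 6; the closest known reactions are copper bis(oxazoline)-catalysed enantioselective Claisen rearrangements of 2-alkoxycarbonyl allyl vinyl ethers, chiral Lewis acid-catalysed aromatic Claisen rearrangements of chelating allyl naphthyl ethers and achiral Lewis acid-accelerated aromatic Claisen rearrangements, none of which has been used to create an acyclic diarylmethine stereocentre from an ortho-acylphenyl cinnamyl ether.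

Step 5
Reactants: 8 methyl 3-(4-hydroxyphenyl)propanoate
Product: 9 methyl 3-[4-(methoxymethoxy)phenyl]propanoate
Conditions: MOMCl (1.2 equiv), i-Pr2NEt (1.5 equiv), CH2Cl2, 0 °C → rt
Reagents that add atoms: chloromethyl methyl ether, COCCl
Why: Williamson-type MOM protection of the only acidic hydroxyl; the methyl ester is inert to the amine base.

Step 6
Reactants: 9 methyl 3-[4-(methoxymethoxy)phenyl]propanoate
Product: 11 3-[4-(methoxymethoxy)phenyl]propanal, via aluminium hemiacetal 10 (not isolated)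
Conditions: i-Bu2AlH (1.05 equiv), CH2Cl2, −78 °C; then aq potassium sodium tartrate
Reagents that add atoms: none
Why: Partial ester reduction with one equivalent of i-Bu2AlH, in which the tetrahedral aluminium hemiacetal 10 does not collapse at −78 °C, so the aldehyde is released only on work-up and is not over-reduced.

Step 7
Reactants: 11 3-[4-(methoxymethoxy)phenyl]propanal
Product: 13 (3R)-1-[4-(methoxymethoxy)phenyl]hex-5-en-3-ol, via stannyl ether 12 (not isolated)
Conditions: (S)-BINOL (10 mol %), Ti(O-i-Pr)4 (10 mol %), 4 Å MS, CH2=CHCH2SnBu3 (1.2 equiv), CH2Cl2, −20 °C; then aq NaHCO3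
Reagents that add atoms: allyltributylstannane, C=CC[Sn](CCCC)(CCCC)CCCC
Why: Keck asymmetric allylation, in which the (S)-BINOL–titanium Lewis acid binds the aldehyde and shields its Re face, so the allylstannane adds to the Si face and sets the (R) carbinol centre (C-3 of the heptanoid), the stannyl ether 12 being hydrolysed on work-up.

Step 8
Reactants: 7 4-[(1S)-1-[3-acetyl-2-hydroxy-4-methoxy-6-(methoxymethoxy)phenyl]prop-2-en-1-yl]phenyl 2,2-dimethylpropanoate; 13 (3R)-1-[4-(methoxymethoxy)phenyl]hex-5-en-3-ol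
Product: 14 4-[(1S,2E,5R)-1-[3-acetyl-2-hydroxy-4-methoxy-6-(methoxymethoxy)phenyl]-5-hydroxy-7-[4-(methoxymethoxy)phenyl]hept-2-en-1-yl]phenyl 2,2-dimethylpropanoate
Conditions: second-generation Hoveyda–Grubbs catalyst RuCl2(H2IMes)(=CH-C6H4-2-O-i-Pr) (5 mol %), 1,4-benzoquinone (10 mol %), 13 (3 equiv), CH2Cl2, 40 °C
Reagents that add atoms: none
Why: Olefin cross-metathesis, in which the hindered 3,3-diarylpropene homodimerises slowly while the unhindered homoallylic alcohol in excess exchanges readily, so the cross product dominates and the bulky allylic carbon enforces the E geometry; benzoquinone traps ruthenium hydrides that would move the double bond into conjugation, and neither stereocentre takes part.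

Step 9
Reactants: 14 4-[(1S,2E,5R)-1-[3-acetyl-2-hydroxy-4-methoxy-6-(methoxymethoxy)phenyl]-5-hydroxy-7-[4-(methoxymethoxy)phenyl]hept-2-en-1-yl]phenyl 2,2-dimethylpropanoate; 15 benzaldehyde
Product: 18 (2E)-1-[2-hydroxy-3-[(1S,2E,5R)-5-hydroxy-1-(4-hydroxyphenyl)-7-[4-(methoxymethoxy)phenyl]hept-2-en-1-yl]-6-methoxy-4-(methoxymethoxy)phenyl]-3-phenylprop-2-en-1-one, via free phenol 16 (not isolated), via aldol adduct 17 (not isolated)
Conditions: 15 (3 equiv), KOH (50% aq, 20 equiv), EtOH, argon, 0 °C → rt, 36 h; then 1 M HCl to pH 5 at 0 °C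
Reagents that add atoms: none
Why: Claisen–Schmidt aldol condensation, in which hydroxide first cleaves the aryl pivalate to phenol 16, the methyl ketone enolate then adds to benzaldehyde and aldol 17 loses water by E1cB to the E-enone; the MOM ethers are base-stable and the C-7 hydrogen is far too weakly acidic for hydroxide, so both stereocentres are kept.

Step 10
Reactants: 18 (2E)-1-[2-hydroxy-3-[(1S,2E,5R)-5-hydroxy-1-(4-hydroxyphenyl)-7-[4-(methoxymethoxy)phenyl]hept-2-en-1-yl]-6-methoxy-4-(methoxymethoxy)phenyl]-3-phenylprop-2-en-1-one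
Product: 19 (2E)-1-[2,4-dihydroxy-3-[(1S,2E,5R)-5-hydroxy-1,7-bis(4-hydroxyphenyl)hept-2-en-1-yl]-6-methoxyphenyl]-3-phenylprop-2-en-1-one
Conditions: HCl (1.25 M in MeOH), rt
Reagents that add atoms: none
Why: Acid-catalysed acetal exchange with methanol removes both aryl MOM ethers at room temperature; such mild conditions are known to spare 2'-hydroxy-6'-methoxychalcones from ring closure to the flavanone and do not ionise the C-7–ring A bond, so the chalcone geometry and both stereocentres are unchanged.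

**Compound list**

1 | 1-(2,4-dihydroxy-6-methoxyphenyl)ethan-1-one (2',4'-dihydroxy-6'-methoxyacetophenone) | COc1cc(O)cc(O)c1C(C)=O | starting material
2 | 1-[2-hydroxy-6-methoxy-4-(methoxymethoxy)phenyl]ethan-1-one | COCOc1cc(O)c(C(C)=O)c(OC)c1 | intermediate
3 | 4-[(1E)-3-hydroxyprop-1-en-1-yl]phenol (p-coumaryl alcohol) | OC/C=C/c1ccc(O)cc1 | starting material
4 | 4-[(1E)-3-hydroxyprop-1-en-1-yl]phenyl 2,2-dimethylpropanoate | OC/C=C/c1ccc(OC(=O)C(C)(C)C)cc1 | intermediate
5 | 4-[(1E)-3-[2-acetyl-3-methoxy-5-(methoxymethoxy)phenoxy]prop-1-en-1-yl]phenyl 2,2-dimethylpropanoate | CC(=O)c1c(OC)cc(OCOC)cc1OC/C=C/c1ccc(OC(=O)C(C)(C)C)cc1 | intermediate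
6 | ortho-dienone formed in the flask: 4-[(1R)-1-[(1R)-3-acetyl-4-methoxy-6-(methoxymethoxy)-2-oxocyclohexa-3,5-dien-1-yl]prop-2-en-1-yl]phenyl 2,2-dimethylpropanoate | CC(=O)C1=C(OC)C=C(OCOC)[C@@H]([C@@H](C=C)c2ccc(OC(=O)C(C)(C)C)cc2)C1=O | intermediate
7 | 4-[(1S)-1-[3-acetyl-2-hydroxy-4-methoxy-6-(methoxymethoxy)phenyl]prop-2-en-1-yl]phenyl 2,2-dimethylpropanoate | COc1cc(OCOC)c([C@@H](C=C)c2ccc(OC(=O)C(C)(C)C)cc2)c(O)c1C(C)=O | intermediate
8 | methyl 3-(4-hydroxyphenyl)propanoate | COC(=O)CCc1ccc(O)cc1 | starting material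
9 | methyl 3-[4-(methoxymethoxy)phenyl]propanoate | COCOc1ccc(CCC(=O)OC)cc1 | intermediate
10 | aluminium hemiacetal formed in the flask: [1-methoxy-3-[4-(methoxymethoxy)phenyl]propoxy]bis(2-methylpropyl)alumane (hemiacetal carbon not controlled) | COCOc1ccc(CCC(OC)O[Al](CC(C)C)CC(C)C)cc1 | intermediate
11 | 3-[4-(methoxymethoxy)phenyl]propanal | COCOc1ccc(CCC=O)cc1 | intermediate
12 | stannyl ether formed in the flask: tributyl{[(3R)-1-[4-(methoxymethoxy)phenyl]hex-5-en-3-yl]oxy}stannane | C=CC[C@H](O[Sn](CCCC)(CCCC)CCCC)CCc1ccc(OCOC)cc1 | intermediate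
13 | (3R)-1-[4-(methoxymethoxy)phenyl]hex-5-en-3-ol | C=CC[C@H](O)CCc1ccc(OCOC)cc1 | intermediate
14 | 4-[(1S,2E,5R)-1-[3-acetyl-2-hydroxy-4-methoxy-6-(methoxymethoxy)phenyl]-5-hydroxy-7-[4-(methoxymethoxy)phenyl]hept-2-en-1-yl]phenyl 2,2-dimethylpropanoate | COc1cc(OCOC)c([C@@H](/C=C/C[C@H](O)CCc2ccc(OCOC)cc2)c2ccc(OC(=O)C(C)(C)C)cc2)c(O)c1C(C)=O | intermediate
15 | benzaldehyde | O=Cc1ccccc1 | starting material
16 | free phenol formed in the flask: 1-[2-hydroxy-3-[(1S,2E,5R)-5-hydroxy-1-(4-hydroxyphenyl)-7-[4-(methoxymethoxy)phenyl]hept-2-en-1-yl]-6-methoxy-4-(methoxymethoxy)phenyl]ethan-1-one | COc1cc(OCOC)c([C@@H](/C=C/C[C@H](O)CCc2ccc(OCOC)cc2)c2ccc(O)cc2)c(O)c1C(C)=O | intermediate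
17 | aldol adduct formed in the flask: 3-hydroxy-1-[2-hydroxy-3-[(1S,2E,5R)-5-hydroxy-1-(4-hydroxyphenyl)-7-[4-(methoxymethoxy)phenyl]hept-2-en-1-yl]-6-methoxy-4-(methoxymethoxy)phenyl]-3-phenylpropan-1-one (both epimers at the new carbinol carbon) | COc1cc(OCOC)c([C@@H](/C=C/C[C@H](O)CCc2ccc(OCOC)cc2)c2ccc(O)cc2)c(O)c1C(=O)CC(O)c1ccccc1 | intermediate
18 | (2E)-1-[2-hydroxy-3-[(1S,2E,5R)-5-hydroxy-1-(4-hydroxyphenyl)-7-[4-(methoxymethoxy)phenyl]hept-2-en-1-yl]-6-methoxy-4-(methoxymethoxy)phenyl]-3-phenylprop-2-en-1-one | COc1cc(OCOC)c([C@@H](/C=C/C[C@H](O)CCc2ccc(OCOC)cc2)c2ccc(O)cc2)c(O)c1C(=O)/C=C/c1ccccc1 | intermediate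
19 | (2E)-1-[2,4-dihydroxy-3-[(1S,2E,5R)-5-hydroxy-1,7-bis(4-hydroxyphenyl)hept-2-en-1-yl]-6-methoxyphenyl]-3-phenylprop-2-en-1-one | COc1cc(O)c([C@@H](/C=C/C[C@H](O)CCc2ccc(O)cc2)c2ccc(O)cc2)c(O)c1C(=O)/C=C/c1ccccc1 | target

**Totals**

Total step count: 10.
Longest linear sequence: 6 steps (steps 1, 3, 4, 8, 9, 10 from 1; equally steps 5, 6, 7, 8, 9, 10 from 8).

**Three steps most likely to fail**

Step 4 (the proposed enantioselective aromatic Claisen rearrangement).
- The rearrangement may need warming, and the chelating product 7 may slow turnover.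
- The allyl fragment may ionise, which would show as linear cinnamyl C-alkylation and low ee.
- The sense of induction is a model prediction. If it is opposite, the (S,S) ligand is used.
- Fallback, known chemistry: substrate-controlled 1,3-chirality transfer. It sets out from phenol 2 and comes back to the route at 14.
- Commercial (E)-4-(4-hydroxyphenyl)but-3-en-2-one is pivaloylated (PivCl, Et3N, CH2Cl2) to the enone 4-[(1E)-3-oxobut-1-en-1-yl]phenyl pivalate F1.
- Corey–Bakshi–Shibata reduction with the (S)-methyl oxazaborolidine and catecholborane gives the (R)-allylic alcohol F2.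
- Mitsunobu etherification with 2 (PPh3, DIAD) inverts the carbinol to the (S)-aryl ether F3.
- A thermal aromatic Claisen rearrangement (N,N-diethylaniline, 170 °C) passes through the transient ortho-dienone F4. Its chair transition state, with the methyl group pseudo-equatorial, carries the C–O stereocentre across the allyl unit and gives the (1S,2E)-but-2-enyl phenol F5.
- Cross-metathesis of F5 with 13 under the step 8 conditions, with propene lost in place of ethylene, gives 14.

Step 8 (cross-metathesis at a very hindered diarylmethine).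
- Turnover may be slow, or the double bond may migrate into conjugation, which would destroy C-7.
- Fallback: no metathesis on the hindered alkene; the whole chain is carried through the rearrangement. It sets out from 13 (with phenol 2) and comes back at 14.
- 13 is silylated (TBSCl, imidazole, DMF) to the silyl ether F6.
- Tsuji–Wacker oxidation (PdCl2 10 mol %, CuCl, O2, DMF/H2O) gives the methyl ketone F7.
- 4-Hydroxybenzaldehyde is pivaloylated to 4-formylphenyl pivalate F8, which is condensed with F7 (pyrrolidine, AcOH, THF) to the E-enone F9.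
- Reduction with the (S)-methyl oxazaborolidine and catecholborane gives the (3R)-allylic alcohol F10.
- Mitsunobu etherification with 2 gives the (3S)-ether F11.
- Thermal Claisen rearrangement (N,N-diethylaniline, 170 °C) through the transient ortho-dienone F12 gives the silyl-protected phenol F13, with the E-alkene and the (S) centre made in one event.
- HF·pyridine in THF removes the silyl group and gives 14.

Step 10 (acid on the finished 2'-hydroxychalcone).
- The chalcone may close to the flavanone, or C-7 may epimerise by reversible ionisation.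
- Fallback: all acid-labile groups are removed before the enone exists, and the base-mediated condensation is made the last step. It sets out from 14 and comes back at 19.
- K2CO3 in MeOH cleaves the pivalate and gives phenol 16, isolated here.
- Methanolic HCl removes both MOM groups from this acetophenone, which has no enone to cyclise, and gives the pentahydroxy ketone F14.
- Claisen–Schmidt condensation of F14 with benzaldehyde 15 (KOH 60% aq, EtOH, argon, rt, 48 h; cold acidification to pH 5) passes through the aldol adduct F15 and gives 19 directly.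

Further compounds
F1 | step 4 | 4-[(1E)-3-oxobut-1-en-1-yl]phenyl 2,2-dimethylpropanoate | CC(=O)/C=C/c1ccc(OC(=O)C(C)(C)C)cc1
F2 | step 4 | 4-[(1E,3R)-3-hydroxybut-1-en-1-yl]phenyl 2,2-dimethylpropanoate | C[C@@H](O)/C=C/c1ccc(OC(=O)C(C)(C)C)cc1
F3 | step 4 | 4-[(1E,3S)-3-[2-acetyl-3-methoxy-5-(methoxymethoxy)phenoxy]but-1-en-1-yl]phenyl 2,2-dimethylpropanoate | CC(=O)c1c(OC)cc(OCOC)cc1O[C@@H](C)/C=C/c1ccc(OC(=O)C(C)(C)C)cc1
F4 | step 4 | 4-[(1R,2E)-1-[(1R)-3-acetyl-4-methoxy-6-(methoxymethoxy)-2-oxocyclohexa-3,5-dien-1-yl]but-2-en-1-yl]phenyl 2,2-dimethylpropanoate | CC(=O)C1=C(OC)C=C(OCOC)[C@@H]([C@@H](/C=C/C)c2ccc(OC(=O)C(C)(C)C)cc2)C1=O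
F5 | step 4 | 4-[(1S,2E)-1-[3-acetyl-2-hydroxy-4-methoxy-6-(methoxymethoxy)phenyl]but-2-en-1-yl]phenyl 2,2-dimethylpropanoate | COc1cc(OCOC)c([C@@H](/C=C/C)c2ccc(OC(=O)C(C)(C)C)cc2)c(O)c1C(C)=O
F6 | step 8 | tert-butyl{[(3R)-1-[4-(methoxymethoxy)phenyl]hex-5-en-3-yl]oxy}dimethylsilane | C=CC[C@H](O[Si](C)(C)C(C)(C)C)CCc1ccc(OCOC)cc1
F7 | step 8 | (4R)-4-{[tert-butyl(dimethyl)silyl]oxy}-6-[4-(methoxymethoxy)phenyl]hexan-2-one | CC(=O)C[C@H](O[Si](C)(C)C(C)(C)C)CCc1ccc(OCOC)cc1
F8 | step 8 | 4-formylphenyl 2,2-dimethylpropanoate | O=Cc1ccc(OC(=O)C(C)(C)C)cc1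
F9 | step 8 | 4-[(1E,5R)-5-{[tert-butyl(dimethyl)silyl]oxy}-7-[4-(methoxymethoxy)phenyl]-3-oxohept-1-en-1-yl]phenyl 2,2-dimethylpropanoate | CC(C)(C)C(=O)Oc1ccc(/C=C/C(=O)C[C@H](O[Si](C)(C)C(C)(C)C)CCc2ccc(OCOC)cc2)cc1
F10 | step 8 | 4-[(1E,3R,5R)-5-{[tert-butyl(dimethyl)silyl]oxy}-3-hydroxy-7-[4-(methoxymethoxy)phenyl]hept-1-en-1-yl]phenyl 2,2-dimethylpropanoate | CC(C)(C)C(=O)Oc1ccc(/C=C/[C@H](O)C[C@H](O[Si](C)(C)C(C)(C)C)CCc2ccc(OCOC)cc2)cc1
F11 | step 8 | 4-[(1E,3S,5R)-3-[2-acetyl-3-methoxy-5-(methoxymethoxy)phenoxy]-5-{[tert-butyl(dimethyl)silyl]oxy}-7-[4-(methoxymethoxy)phenyl]hept-1-en-1-yl]phenyl 2,2-dimethylpropanoate | CC(=O)c1c(OC)cc(OCOC)cc1O[C@H](/C=C/c1ccc(OC(=O)C(C)(C)C)cc1)C[C@H](O[Si](C)(C)C(C)(C)C)CCc1ccc(OCOC)cc1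
F12 | step 8 | 4-[(1R,2E,5R)-1-[(1R)-3-acetyl-4-methoxy-6-(methoxymethoxy)-2-oxocyclohexa-3,5-dien-1-yl]-5-{[tert-butyl(dimethyl)silyl]oxy}-7-[4-(methoxymethoxy)phenyl]hept-2-en-1-yl]phenyl 2,2-dimethylpropanoate | CC(=O)C1=C(OC)C=C(OCOC)[C@@H]([C@@H](/C=C/C[C@H](O[Si](C)(C)C(C)(C)C)CCc2ccc(OCOC)cc2)c2ccc(OC(=O)C(C)(C)C)cc2)C1=O
F13 | step 8 | 4-[(1S,2E,5R)-1-[3-acetyl-2-hydroxy-4-methoxy-6-(methoxymethoxy)phenyl]-5-{[tert-butyl(dimethyl)silyl]oxy}-7-[4-(methoxymethoxy)phenyl]hept-2-en-1-yl]phenyl 2,2-dimethylpropanoate | COc1cc(OCOC)c([C@@H](/C=C/C[C@H](O[Si](C)(C)C(C)(C)C)CCc2ccc(OCOC)cc2)c2ccc(OC(=O)C(C)(C)C)cc2)c(O)c1C(C)=O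
F14 | step 10 | 1-[2,4-dihydroxy-3-[(1S,2E,5R)-5-hydroxy-1,7-bis(4-hydroxyphenyl)hept-2-en-1-yl]-6-methoxyphenyl]ethan-1-one | COc1cc(O)c([C@@H](/C=C/C[C@H](O)CCc2ccc(O)cc2)c2ccc(O)cc2)c(O)c1C(C)=O
F15 | step 10 | 1-[2,4-dihydroxy-3-[(1S,2E,5R)-5-hydroxy-1,7-bis(4-hydroxyphenyl)hept-2-en-1-yl]-6-methoxyphenyl]-3-hydroxy-3-phenylpropan-1-one (both epimers at the new carbinol carbon) | COc1cc(O)c([C@@H](/C=C/C[C@H](O)CCc2ccc(O)cc2)c2ccc(O)cc2)c(O)c1C(=O)CC(O)c1ccccc1
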